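**The charge.** Take a small charge of solid E, cE 27 mM, in L at cL 81.0 mM and 35 °C, and keep the books in percent of that E. L is charged at more than E, so E is the limiting reagent if one L goes with one E. The oak run is this flask followed so far, and the larch run is an earlier flask.

| setting | oak | larch | flask |
|---|---|---|---|
| E | 27 mM | 18 mM | 27 mM |
| L | 81 mM | 81 mM | 81.0 mM |
| temperature | 35 °C | 20 °C | 35 °C |
| remark | the very flask that is asked about, followed so far | run made earlier |  |
| time |  |  | 12 h |

| run | time / min | Q / % | E / % |
|---|---|---|---|
| oak | 50.0 | 38.5 | 0.8 |
| oak | 80.0 | 50.6 | 0 |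
| oak | 150 | 53.5 | 0 |
| oak | 300 | 52.8 | 0 |
| oak | 600 | 53.6 | 0.3 |
| larch | 8.00 | 1.3 | 75.6 |
| larch | 20.0 | 7.1 | 49.3 |
| larch | 40.0 | 21.2 | 20.6 |
| larch | 60.0 | 37.0 | 0 |
| larch | 80.0 | 51.2 | 0.3 |

(readings scatter by 0.5 percentage points)

- E is a solid; its amount is given per volume of the solution
- Q that was removed still counts
- the earlier runs were read with a standard deviation of 0.5 percentage points
- at the start none of E is in solution
- additions bring no volume worth counting

- north-west: at 12 h take out 90% of the Q then present, then wait 6.0 h
- south-west: at 12 h raise the temperature by 25 K, then wait 6.0 h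
- north-east: at 12 h add L, 50.0% of the amount charged, then wait 6.0 h
- west: change nothing and wait 6.0 h more

- Q, in percent of the E first charged, at 12 h
- what to do for the largest gain in Q; "none" if nothing gains more than 2 percentage points (north-west / south-west / north-east / west / none)
- Q present, with what was taken out counted in, in percent of the E first charged, after north-west
- Q present, with what was taken out counted in, in percent of the E first charged, after west

**First entries.** In the oak run, enter solid E: 0.8% after 50.0 min, then 0% after 80.0 min. Q reads 38.5% and 50.6% at those times. Later it reads 53.5%, 52.8% and 53.6%, so enter their mean, 53.3%, as the plateau.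

**Open entry.** That leaves 46.7% of the E in the oak run neither solid nor Q, and no reading names it. Do not blame a shortage of L: one L per Q takes 14.4 mM, less than the 81.0 mM charged.

**Waiting pool.** Now take the gap between Q and the plateau in the oak run. It falls from 15 percentage points to 2.7 points between the first two readings, so, read as a first-order fall, it halves every 12.2 min. Call that reading the pool half-life. From 80.0 min to 12 h, count 52.4 pool half-lives. My reckoning therefore puts Q at the plateau at 12 h. The first and last plateau readings of Q in the oak run stand 450 min apart and differ by 0.1 points, and a reading scatters by 0.5 points, so I treat the open entry as lost to Q and expect no option to gain.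

**The forecast.** It gives 53.3% (52.6% to 54%), best none, north-west 53.5% (up to 58%) and west 53.3%. The likeliest cause it names is “a competing, strongly temperature-dependent loss of the dissolved intermediate to waste”.

**The result.** The flask gives 53.8% at 12 h, the best move is none, and the open entry is D, which stands at 46.2% with each D counted as two.

    E ⇌ G, rate k1*(cs1 - [G]) while solid is left; crystals form when [G] > cs1 (solubility = 14.0 mM, k = 0.0330 min⁻¹)
    G + L → Q (k = 0.660 M⁻¹ min⁻¹, Ea = 53.0 kJ mol⁻¹)
    2 E → D (k = 1.10 M⁻¹ min⁻¹, Ea = 65.0 kJ mol⁻¹)
    (constants at 35 °C)

**Count again.** Here G is dissolved E. This flask holds G at 5.68% after 72.0 min. Up to 360 min, count 23.6 pool half-lives of 12.2 min, and G then stands at 0%. The same flask at 60 °C has 59.0 of these 35 °C half-lives in its 12 h, and it ends with G at 0%, Q at 27.4% and D at 72.6%.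

The numbers in the tables are simulated for an exercise, and the scatter is random.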